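The runs were computed from invented constants, noise included.

The racemization catalyst is a small charge, 2.5 mM in Wednesday's run against 0.76 M of each substrate. Yet Wednesday's left-handed product reaches 62.0% of the substrates charged, more than the fraction 0.5 that was left-handed at the start, so right-handed substrate has been turned into left-handed substrate.

| setting | Wednesday's | green | blue | ochre |
|---|---|---|---|---|
| left-handed substrate | 0.76 M | 0.76 M | 0.76 M | 0.76 M |
| right-handed substrate | 0.76 M | 0.76 M | 0.76 M | 0.76 M |
| coupling partner | 2.28 M | 2.28 M | 2.28 M | 2.28 M |
| free catalyst | 120 mM | 120 mM | 200 mM | 300 mM |
| racemization catalyst | 2.5 mM | 3.8 mM | 3.8 mM | 3.8 mM |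
| remark | run made earlier |  |  |  |
| time |  | 8.0 h | 8.0 h | 8.0 h |

Wednesday's run (percent of the left-handed substrate and right-handed substrate together charged)

| time / min | left-handed product / % | right-handed product / % |
|---|---|---|
| 8.00 | 23.6 | 11.4 |
| 12.0 | 28.7 | 15.1 |
| 20.0 | 38.2 | 21.3 |
| 40.0 | 51.9 | 27.4 |
| 60.0 | 57.4 | 30.5 |
| 90.0 | 62.0 | 34.3 |

(each reading ± 1 percentage point)

1. excess of left-handed product over right-handed product at the end for green, blue, ochre, in this order
2. the shape of the row from first to last (rises all the way / rises, then falls / hardly changes / falls, then rises / falls all the way)

- free catalyst is single-handed; left-handed substrate and right-handed substrate are mirror images of each other, charged as a racemate, each of them at the stated concentration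
- an excess is the difference of the two amounts in percent of their sum
- "hardly changes" means that all values lie within two and a half points (for a concentration: within two and a half percent of the largest)
- no earlier run changes the charge of free catalyst; that part of a forecast is a guess
- no earlier run changes the charge of racemization catalyst; that part of a forecast is a guess

I reckon in fractions of the substrates charged: p of left-handed product, q of right-handed product. The large part is simple. While the two substrates stand equal, p and q grow at a fixed ratio, the selectivity factor, so (p − q)/(p + q) stays constant with conversion. The small part is a lag: if racemization falls behind, left-handed substrate runs below right-handed substrate, and later product comes out poorer. Wednesday's run therefore gives the number by two ways, pooling p and q: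

readings up to 20.0 min: excess = 30.9%

readings from 40.0 min on: excess = 30.0%

The gap is 0.86 percentage points, less than its own scatter of about 2 points, so the two ways agree and I pool them:

readings together: excess = 30.3%

I carry this reading of Wednesday's run, with its scatter, as the feed excess, the excess of product made while the two substrates stand equal. As a guess, since no earlier run changes either charge, I scale the gap by free catalyst over racemization catalyst:

green: 29.8%

blue: 29.4%

ochre: 28.9%

My row hardly changes. The forecast differs, with 33%, 29% and 25%, falls all the way: “More free catalyst outruns racemization, so the excess falls.”

The flask gives 31.5%, 31.3% and 31.1%, so the row hardly changes.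

coupling partner + free catalyst + right-handed substrate → free catalyst + right-handed product (k = 0.150 M⁻² min⁻¹); left-handed substrate + racemization catalyst ⇌ right-handed substrate + racemization catalyst, rate k2*[racemization catalyst]*[left-handed substrate] forward; the back reaction follows from the equilibrium constant (k = 500 M⁻¹ min⁻¹); coupling partner + free catalyst + left-handed substrate → free catalyst + left-handed product (k = 0.290 M⁻² min⁻¹) In green, the rate at which the left-handed route uses coupling partner over that of the right-handed route is 1.9 at the start and 1.9 at 8.00 h. With 0% of the left-handed substrate left in green, the feed excess puts left-handed product at (1 + excess)/2 = 65.2% of the substrates charged, and green holds 65.8% at 8.00 h. Ochre, with 300 mM of free catalyst, ends at 31.1%, which is 0.80 points from the feed excess.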